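**Retrosynthetic overview**

1. Daucane numbering is used: C1 is the methyl-bearing fusion carbon, C2 and C3 are CH2, C4 is the isopropyl carbinol, C5 the fusion CH, C6 the ester carbon, C7 a CH2, C8(CH3)=C9 the alkene, C10 a CH2. α is the face opposite the C1 methyl. The last disconnections are the C6 ester (acylation), the C4–isopropyl bond (addition to a C4 ketone) and C6–O/C5–H (conjugate borylation–oxidation of a C5=C6 enone).
2. The strategy rests on the seven-membered ring. In it the quaternary C1 is flanked by C10H2–C9H=C8(CH3)–C7H2, the five-carbon unit that an isopropenylcyclopropane releases when its C9–C1 bond opens. C5–C6 is a two-carbon unit held to C1 by the C2–C3–C4 chain of the five-membered ring.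
3. Key disconnection: C1–C5 and C6–C7, made in one rhodium-catalysed [5+2] cycloaddition of a cis yne–vinylcyclopropane. The cyclopentanone closes first (alkyne insertion) and the cycloheptadiene second (reductive elimination), in the same operation.
4. The cycloaddition precursor comes from nerol. Its Z-alkene gives the cis cyclopropane in an asymmetric Simmons–Smith reaction that sets C1; the CH2OH group becomes the isopropenyl group and the prenyl end is cut down to the ethynyl ketone.

Key step: step 9

Assumption: the (4R,5R)-dioxaborolane is taken to deliver methylene to nerol with the facial sense it shows for cinnamyl alcohol; if the sense proved opposite, the (4S,5S)-controller would be used.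

**Route**

Step 1
Reactants: 1 nerol
Product: 2 [(1S,2R)-2-methyl-2-(4-methylpent-3-en-1-yl)cyclopropyl]methanol
Conditions: Zn(CH2I)2·DME (from Et2Zn, CH2I2, DME; 2.2 equiv), (4R,5R)-2-butyl-N,N,N',N'-tetramethyl-1,3,2-dioxaborolane-4,5-dicarboxamide (1.2 equiv), CH2Cl2, −10 °C to rt; aq NaOH work-up
Reagents that add atoms: diiodomethane, ICI
Why: In this Charette asymmetric cyclopropanation (a Simmons–Smith reaction) the zinc alkoxide of the allylic alcohol is bound by the chiral dioxaborolane, which steers Zn(CH2I)2 to one face of the allylic alkene; the Z geometry becomes the cis relation of CH2OH and the homoprenyl chain, both ring stereocentres (future C1 and C9) are set, and the remote alkene, which has no directing hydroxyl, should stay untouched.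

Step 2
Reactants: 2 [(1S,2R)-2-methyl-2-(4-methylpent-3-en-1-yl)cyclopropyl]methanol
Product: 3 (1S,2R)-2-methyl-2-(4-methylpent-3-en-1-yl)cyclopropane-1-carbaldehyde
Conditions: Dess–Martin periodinane (DMP), CH2Cl2, 0 °C to rt
Reagents that add atoms: none
Why: Dess–Martin oxidation of a primary alcohol is neutral and mild, so the cyclopropane CH next to the new aldehyde should not epimerise and the trisubstituted alkene is inert.

Step 3
Reactants: 3 (1S,2R)-2-methyl-2-(4-methylpent-3-en-1-yl)cyclopropane-1-carbaldehyde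
Product: 4 1-[(1S,2R)-2-methyl-2-(4-methylpent-3-en-1-yl)cyclopropyl]ethan-1-ol (both carbinol epimers)
Conditions: MeMgBr, THF, −78 to 0 °C; then pH 7 buffer
Reagents that add atoms: methylmagnesium bromide, C[Mg]Br
Why: Grignard addition to an aldehyde; the new carbinol centre forms without control, which does not matter because it is oxidised in the next step.

Step 4
Reactants: 4 1-[(1S,2R)-2-methyl-2-(4-methylpent-3-en-1-yl)cyclopropyl]ethan-1-ol
Product: 5 1-[(1S,2R)-2-methyl-2-(4-methylpent-3-en-1-yl)cyclopropyl]ethan-1-one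
Conditions: DMP, CH2Cl2, 0 °C to rt
Reagents that add atoms: none
Why: Dess–Martin oxidation of the secondary alcohol merges both epimers into the cyclopropyl methyl ketone without touching the ring stereocentres.

Step 5
Reactants: 5 1-[(1S,2R)-2-methyl-2-(4-methylpent-3-en-1-yl)cyclopropyl]ethan-1-one
Product: 7 3-[(1R,2S)-2-acetyl-1-methylcyclopropyl]propanal, via secondary ozonide 6 (not isolated)
Conditions: O3, CH2Cl2, −78 °C; then PPh3, −78 °C to rt
Reagents that add atoms: ozone, [O-][O+]=O
Why: Ozonolysis with reductive work-up cleaves the only alkene present; it is placed before the isopropenyl group is installed so that no second alkene competes, and the ketone and cyclopropane are inert to ozone.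

Step 6
Reactants: 7 3-[(1R,2S)-2-acetyl-1-methylcyclopropyl]propanal; 8 ethynylmagnesium bromide
Product: 9 1-[(1S,2R)-2-(3-hydroxypent-4-yn-1-yl)-2-methylcyclopropyl]ethan-1-one (both carbinol epimers)
Conditions: ethynylmagnesium bromide (1.1 equiv), THF, −78 °C; then pH 7 buffer
Reagents that add atoms: ethynylmagnesium bromide (8), C#C[Mg]Br
Why: Grignard addition is chemoselective because the aldehyde is far more electrophilic than the hindered cyclopropyl methyl ketone at low temperature with about one equivalent of reagent; the carbinol centre is removed in step 8.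

Step 7
Reactants: 9 1-[(1S,2R)-2-(3-hydroxypent-4-yn-1-yl)-2-methylcyclopropyl]ethan-1-one
Product: 10 5-[(1R,2R)-1-methyl-2-(prop-1-en-2-yl)cyclopropyl]pent-1-yn-3-ol (both carbinol epimers)
Conditions: Ph3PCH3Br, KOtBu (3 equiv each), THF, 0 °C to rt
Reagents that add atoms: methyltriphenylphosphonium bromide, C[P+](c1ccccc1)(c1ccccc1)c1ccccc1.[Br-]
Why: Wittig methylenation of a methyl ketone tolerates the free hydroxyl when excess ylide is used, and the cyclopropane CH next to the ketone resists deprotonation (a cyclopropyl enolate is strained), so the cis relation of the isopropenyl group and the tether should survive.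

Step 8
Reactants: 10 5-[(1R,2R)-1-methyl-2-(prop-1-en-2-yl)cyclopropyl]pent-1-yn-3-ol
Product: 11 5-[(1R,2R)-1-methyl-2-(prop-1-en-2-yl)cyclopropyl]pent-1-yn-3-one
Conditions: DMP, CH2Cl2, 0 °C to rt; used without storage
Reagents that add atoms: none
Why: Dess–Martin oxidation converts secondary propargylic alcohols into terminal ynones under neutral conditions that leave the vinylcyclopropane intact.

Step 9
Reactants: 11 5-[(1R,2R)-1-methyl-2-(prop-1-en-2-yl)cyclopropyl]pent-1-yn-3-one
Product: 12 (3aR)-3a,6-dimethyl-3,3a,4,7-tetrahydroazulen-1(2H)-one (C4 ketone, C5=C6 and C8=C9 in daucane numbering)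
Conditions: [Rh(CO)2Cl]2 (5 mol %), 1,2-dichloroethane (0.02 M), 80 °C, argon
Reagents that add atoms: none
Why: [Rh(CO)2Cl]2 binds the isopropenyl group and the alkyne, which the cis cyclopropane holds on the same face, and monovalent rhodium adds oxidatively into the proximal C9–C1 bond with retention at C1 to give a trivalent rhodium species carrying a π-allyl (C7–C8–C9) and a σ-alkyl (C1) ligand. The alkyne then inserts into Rh–C1, forming C1–C5 and closing the cyclopentanone (5-exo-dig insertion), and reductive elimination between the vinyl carbon C6 and the allyl terminus C7 forms C6–C7 and closes the cyclohepta-1,4-diene, leaving C5=C6 and C8=C9. The closest known reaction type is the rhodium-catalysed intramolecular [5+2] cycloaddition of cis-2-ene-vinylcyclopropanes, joined to the alkyne partners of the classical yne–vinylcyclopropane [5+2]; a conjugated ynone as partner and a fully substituted C1 lie outside the examples on record and are the open points of the route. No new stereocentre arises: C1, set in step 1, is carried through because oxidative addition and insertion both proceed with retention at carbon. The step needs cleavage of C9–C1 and not C9–C10, which two-point binding of rhodium between alkene and tethered alkyne should enforce (the tether on C1 cannot reach a metal inserted at C10), and it needs closure at C7 and not at C9 ([5+2] over [3+2]), which the cis substrate should secure because its allyl unit carries C10 anti, so that bonding at C7 gives a cis C8=C9 alkene inside a seven-membered ring.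

Step 10
Reactants: 12 (3aR)-3a,6-dimethyl-3,3a,4,7-tetrahydroazulen-1(2H)-one
Product: 14 (3aR,8S,8aS)-8-hydroxy-3a,6-dimethyl-3,3a,4,7,8,8a-hexahydroazulen-1(2H)-one (C6–OH α, C5–H α), via boronate 13 (not isolated)
Conditions: CuCl (10 mol %), Xantphos (10 mol %), NaOtBu (10 mol %), B2pin2 (1.2 equiv), MeOH (2 equiv), THF, rt; then NaBO3·4H2O, THF/H2O, 0 °C to rt
Reagents that add atoms: sodium perborate (oxygen of the C6 hydroxyl), [Na+].[Na+].O[B-]1(O)OO[B-](O)(O)OO1; bis(pinacolato)diboron (boron of intermediate 13 only), CC1(C)OB(OC1(C)C)B1OC(C)(C)C(C)(C)O1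
Why: Copper-catalysed conjugate borylation touches only the enone; the boryl group should add to C6 from the α-face, away from the C1 methyl that sits 1,3 to C6, methanol should protonate the enolate at C5 from the same face to give the trans ring fusion, and perborate replaces boron by oxygen with retention.

Step 11
Reactants: 14 (3aR,8S,8aS)-8-hydroxy-3a,6-dimethyl-3,3a,4,7,8,8a-hexahydroazulen-1(2H)-one; 15 isopropylmagnesium chloride
Product: 16 (3R,3aS,4S,8aR)-6,8a-dimethyl-3-(propan-2-yl)-1,2,3,3a,4,5,8,8a-octahydroazulene-3,4-diol (C4–OH β, C6–OH α)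
Conditions: CeCl3 (anhydrous, 4 equiv), THF, rt; then isopropylmagnesium chloride (4 equiv), −78 to 0 °C; then H2O
Reagents that add atoms: isopropylmagnesium chloride (15), CC(C)[Mg]Cl
Why: The weakly basic iPrMgCl/CeCl3 reagent adds 1,2 and suppresses enolisation and β-hydride reduction; the first equivalent converts the C6 hydroxyl into an alkoxide that chelates the C4 carbonyl, and isopropyl should enter from the α-face because the C1 methyl blocks the β-trajectory, which gives the β-hydroxyl at C4.

Step 12
Reactants: 16 (3R,3aS,4S,8aR)-6,8a-dimethyl-3-(propan-2-yl)-1,2,3,3a,4,5,8,8a-octahydroazulene-3,4-diol; 17 3,4-dimethoxybenzoyl chloride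
Product: 18 [(3R,3aS,4S,8aR)-3-hydroxy-6,8a-dimethyl-3-(propan-2-yl)-1,2,3,3a,4,5,8,8a-octahydroazulen-4-yl] 3,4-dimethoxybenzoate (target)
Conditions: 3,4-dimethoxybenzoyl chloride (1.5 equiv), Et3N, 4-(dimethylamino)pyridine (DMAP, 0.2 equiv), CH2Cl2, 0 °C to rt
Reagents that add atoms: 3,4-dimethoxybenzoyl chloride (17), COc1ccc(C(=O)Cl)cc1OC
Why: DMAP-catalysed acylation should esterify only the secondary C6 hydroxyl, since the tertiary C4 hydroxyl next to the isopropyl group is too hindered to react, and no stereocentre is touched.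

**Compound list**

1 | nerol, (2Z)-3,7-dimethylocta-2,6-dien-1-ol | CC(C)=CCC/C(C)=C\CO | starting material
2 | [(1S,2R)-2-methyl-2-(4-methylpent-3-en-1-yl)cyclopropyl]methanol | OC[C@H]1C[C@@]1(C)CCC=C(C)C | intermediate
3 | (1S,2R)-2-methyl-2-(4-methylpent-3-en-1-yl)cyclopropane-1-carbaldehyde | O=C[C@H]1C[C@@]1(C)CCC=C(C)C | intermediate
4 | 1-[(1S,2R)-2-methyl-2-(4-methylpent-3-en-1-yl)cyclopropyl]ethan-1-ol, carbinol epimers | CC(O)[C@H]1C[C@@]1(C)CCC=C(C)C | intermediate
5 | 1-[(1S,2R)-2-methyl-2-(4-methylpent-3-en-1-yl)cyclopropyl]ethan-1-one | CC(=O)[C@H]1C[C@@]1(C)CCC=C(C)C | intermediate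
6 | 1-[(1S,2R)-2-[2-(5,5-dimethyl-1,2,4-trioxolan-3-yl)ethyl]-2-methylcyclopropyl]ethan-1-one (secondary ozonide, not isolated) | CC(=O)[C@H]1C[C@@]1(C)CCC2OOC(C)(C)O2 | intermediate
7 | 3-[(1R,2S)-2-acetyl-1-methylcyclopropyl]propanal | CC(=O)[C@H]1C[C@@]1(C)CCC=O | intermediate
8 | ethynylmagnesium bromide | C#C[Mg]Br | starting material
9 | 1-[(1S,2R)-2-(3-hydroxypent-4-yn-1-yl)-2-methylcyclopropyl]ethan-1-one, carbinol epimers | CC(=O)[C@H]1C[C@@]1(C)CCC(O)C#C | intermediate
10 | 5-[(1R,2R)-1-methyl-2-(prop-1-en-2-yl)cyclopropyl]pent-1-yn-3-ol, carbinol epimers | C=C(C)[C@H]1C[C@@]1(C)CCC(O)C#C | intermediate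
11 | 5-[(1R,2R)-1-methyl-2-(prop-1-en-2-yl)cyclopropyl]pent-1-yn-3-one (cycloaddition precursor; isopropenyl and tether cis) | C=C(C)[C@H]1C[C@@]1(C)CCC(=O)C#C | intermediate
12 | (3aR)-3a,6-dimethyl-3,3a,4,7-tetrahydroazulen-1(2H)-one (cycloaddition product) | O=C1CC[C@]2(C)CC=C(C)CC=C12 | intermediate
13 | (3aR,8S,8aR)-3a,6-dimethyl-8-(4,4,5,5-tetramethyl-1,3,2-dioxaborolan-2-yl)-3,3a,4,7,8,8a-hexahydroazulen-1(2H)-one (not isolated) | CC1(C)OB(OC1(C)C)[C@H]2CC(C)=CC[C@@]3(C)CCC(=O)[C@H]23 | intermediate
14 | (3aR,8S,8aS)-8-hydroxy-3a,6-dimethyl-3,3a,4,7,8,8a-hexahydroazulen-1(2H)-one | O[C@H]1CC(C)=CC[C@@]2(C)CCC(=O)[C@H]12 | intermediate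
15 | isopropylmagnesium chloride | CC(C)[Mg]Cl | starting material
16 | (3R,3aS,4S,8aR)-6,8a-dimethyl-3-(propan-2-yl)-1,2,3,3a,4,5,8,8a-octahydroazulene-3,4-diol | O[C@H]1CC(C)=CC[C@@]2(C)CC[C@@](O)(C(C)C)[C@H]12 | intermediate
17 | 3,4-dimethoxybenzoyl chloride | COc1ccc(C(=O)Cl)cc1OC | starting material
18 | [(3R,3aS,4S,8aR)-3-hydroxy-6,8a-dimethyl-3-(propan-2-yl)-1,2,3,3a,4,5,8,8a-octahydroazulen-4-yl] 3,4-dimethoxybenzoate | COc1ccc(C(=O)O[C@H]2CC(C)=CC[C@@]3(C)CC[C@@](O)(C(C)C)[C@H]23)cc1OC | target

**Step count and risk**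

Total step count: 12. Longest linear sequence: 12 steps (nerol to target).

Steps most likely to fail:

Step 9. Oxidative addition at the hindered C9–C1 bond may be slower than oligomerisation of the terminal ynone. The allyl rhodium species may instead close at C9 to the five-membered [3+2] isomer, or a rhodium hydride may move the skipped diene of the product into conjugation. The fallback changes the two-carbon partner from the alkyne to the alkene, the partner for which the [5+2] of cis-2-tethered vinylcyclopropanes is documented, and introduces the C5=C6 unsaturation afterwards. It sets out from keto aldehyde 7. Vinylmagnesium bromide at −78 °C should give the allylic alcohol 1-[(1S,2R)-2-(3-hydroxypent-4-en-1-yl)-2-methylcyclopropyl]ethan-1-one F1. Methylenation as in step 7 should give 5-[(1R,2R)-1-methyl-2-(prop-1-en-2-yl)cyclopropyl]pent-1-en-3-ol F2, and DMP the enone 5-[(1R,2R)-1-methyl-2-(prop-1-en-2-yl)cyclopropyl]pent-1-en-3-one F3. [Rh(CO)2Cl]2 with AgSbF6, or the cationic monovalent rhodium complex [Rh(dppp)]SbF6 (dppp is 1,3-bis(diphenylphosphino)propane), in 1,2-dichloroethane should convert it into the bicyclic ketone (3aR)-3a,6-dimethyl-3,3a,4,7,8,8a-hexahydroazulen-1(2H)-one F4, whose C5 configuration is of no consequence. TMSOTf/Et3N should give the more substituted silyl enol ether trimethyl{[(8aR)-6,8a-dimethyl-1,2,4,5,8,8a-hexahydroazulen-3-yl]oxy}silane F5, and Saegusa–Ito oxidation with Pd(OAc)2 in MeCN comes back to the route at dienone 12.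

Step 10. The enolate may be protonated at C5 from the β-face, which gives the cis ring fusion, and the alkoxide base may shift the C8=C9 alkene through the C7 dienolate. The fallback replaces borylation–oxidation by epoxidation and reductive opening, which sets C5 through a chelated samarium enolate. It sets out from dienone 12. Weitz–Scheffer epoxidation with tBuOOH and DBU should add peroxide at C6 anti to the C1 methyl and give (3aR,8S,8aR)-8,8a-epoxy-3a,6-dimethyl-3,3a,4,7,8,8a-hexahydroazulen-1(2H)-one F6. SmI2 in THF/MeOH at −90 °C should cleave the C5–O bond and, after protonation at C5, come back to the route at hydroxy ketone 14.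

Step 11. The hindered secondary organometallic may reduce the ketone by β-hydride transfer, or enolise it with loss of the C5 configuration, or the alkoxide may undergo retro-aldol ring opening. The fallback uses a smaller sp2 nucleophile on the protected ketol and hydrogenates afterwards. It sets out from hydroxy ketone 14. TESCl and imidazole should give (3aR,8S,8aS)-3a,6-dimethyl-8-(triethylsilyloxy)-3,3a,4,7,8,8a-hexahydroazulen-1(2H)-one F7. Isopropenylmagnesium bromide with CeCl3 should add from the α-face to give (3S,3aS,4S,8aR)-6,8a-dimethyl-3-(prop-1-en-2-yl)-4-(triethylsilyloxy)-1,2,3,3a,4,5,8,8a-octahydroazulen-3-ol F8. H2 with RhCl(PPh3)3 should saturate only the 1,1-disubstituted alkene to give (3R,3aS,4S,8aR)-6,8a-dimethyl-3-(propan-2-yl)-4-(triethylsilyloxy)-1,2,3,3a,4,5,8,8a-octahydroazulen-3-ol F9, and Bu4NF comes back to the route at diol 16.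

**Further compounds**

F1 | step 9 | 1-[(1S,2R)-2-(3-hydroxypent-4-en-1-yl)-2-methylcyclopropyl]ethan-1-one | CC(=O)[C@H]1C[C@@]1(C)CCC(O)C=C
F2 | step 9 | 5-[(1R,2R)-1-methyl-2-(prop-1-en-2-yl)cyclopropyl]pent-1-en-3-ol | C=C(C)[C@H]1C[C@@]1(C)CCC(O)C=C
F3 | step 9 | 5-[(1R,2R)-1-methyl-2-(prop-1-en-2-yl)cyclopropyl]pent-1-en-3-one | C=C(C)[C@H]1C[C@@]1(C)CCC(=O)C=C
F4 | step 9 | (3aR)-3a,6-dimethyl-3,3a,4,7,8,8a-hexahydroazulen-1(2H)-one (C8a epimers) | O=C1CC[C@]2(C)CC=C(C)CCC12
F5 | step 9 | trimethyl{[(8aR)-6,8a-dimethyl-1,2,4,5,8,8a-hexahydroazulen-3-yl]oxy}silane | C[Si](C)(C)OC1=C2CCC(C)=CC[C@@]2(C)CC1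
F6 | step 10 | (3aR,8S,8aR)-8,8a-epoxy-3a,6-dimethyl-3,3a,4,7,8,8a-hexahydroazulen-1(2H)-one | O1[C@H]2CC(C)=CC[C@@]3(C)CCC(=O)[C@]123
F7 | step 11 | (3aR,8S,8aS)-3a,6-dimethyl-8-(triethylsilyloxy)-3,3a,4,7,8,8a-hexahydroazulen-1(2H)-one | CC[Si](CC)(CC)O[C@H]1CC(C)=CC[C@@]2(C)CCC(=O)[C@H]12
F8 | step 11 | (3S,3aS,4S,8aR)-6,8a-dimethyl-3-(prop-1-en-2-yl)-4-(triethylsilyloxy)-1,2,3,3a,4,5,8,8a-octahydroazulen-3-ol | CC[Si](CC)(CC)O[C@H]1CC(C)=CC[C@@]2(C)CC[C@@](O)(C(C)=C)[C@H]12
F9 | step 11 | (3R,3aS,4S,8aR)-6,8a-dimethyl-3-(propan-2-yl)-4-(triethylsilyloxy)-1,2,3,3a,4,5,8,8a-octahydroazulen-3-ol | CC[Si](CC)(CC)O[C@H]1CC(C)=CC[C@@]2(C)CC[C@@](O)(C(C)C)[C@H]12
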